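**Plan**
Retrosynthesis: the five O-protecting groups (four benzyl, one isopropyl) and the two aryl–butyryl bonds of rings A and C are removed first. Ring B is then cut at B1–B6 and B2–B3 (B1 = acetyl-bearing carbon, B2 = O, B3 = CH2–ring C, B4 = O, B5 = CH2–ring A, B6 = O).
Enabling feature: ring B is a hexasubstituted acetylphloroglucinol with oxygen on B2, B4 and B6. B3–B6 is therefore an acetoacetate (C4 = B3, ester carbon C1 = B6) carrying both arylmethyl arms, and B1–B2 is a 4-alkoxybut-3-yn-2-one.
The acetoacetate is cut at its two arms: ArA–CH2 on C2 by Knoevenagel condensation/reduction and ArC–CH2 on C4 by dianion aldol addition/ionic hydrogenation (ArA = 4,6-bis(benzyloxy)-2-methoxy-3-methylphenyl, ArC = 2,6-bis(benzyloxy)-4-methoxy-3-methylphenyl). Both aldehydes come from 2-methylphloroglucinol.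
Forward: rings A and C are present from the start (steps 1–5), the chain and diene are built (steps 6–10), the ynone is made (steps 11–12), ring B is closed and aromatised (step 13), then butyrylation (step 14) and deprotection (step 15).
Stereochemistry: the target has no stereocentre; stereocentres and alkene geometries of intermediates are erased on aromatisation.

Key step: step 13

Remark: the two outer rings of the target are regioisomers (bridge carbon between OMe and OH in ring A, between two OH in ring C), so two different aldehydes are made; intermediates with stereocentres are racemic diastereomer mixtures and the silyl enol ethers are E/Z mixtures, so their SMILES carry no descriptors.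

Step 1
Reactants: 1 2-methylphloroglucinol (2-methylbenzene-1,3,5-triol)
Product: 2 2,4,6-trihydroxy-3-methylbenzaldehyde
Conditions: POCl3, DMF, EtOAc, 0 °C → rt; then H2O, 50 °C
Reagents that add atoms: N,N-dimethylformamide, CN(C)C=O; water, O
Why: Vilsmeier–Haack formylation; the two unsubstituted ring carbons of 1 are equivalent and the first formyl group deactivates the ring against a second.

Step 2
Reactants: 2 2,4,6-trihydroxy-3-methylbenzaldehyde
Product: 3 4,6-bis(benzyloxy)-2-hydroxy-3-methylbenzaldehyde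
Conditions: BnBr (2.05 equiv), K2CO3, DMF, 0 °C → rt
Reagents that add atoms: benzyl bromide, BrCc1ccccc1
Why: Williamson ether synthesis under substrate control: the 4-OH para to the aldehyde is the most acidic, the 6-OH is the less hindered ortho hydroxyl, and the 2-OH, flanked by methyl and hydrogen-bonded to the aldehyde, should remain.

Step 3
Reactants: 3 4,6-bis(benzyloxy)-2-hydroxy-3-methylbenzaldehyde
Product: 4 4,6-bis(benzyloxy)-2-methoxy-3-methylbenzaldehyde (aldehyde A)
Conditions: MeI, K2CO3, DMF, 50 °C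
Reagents that add atoms: iodomethane, CI
Why: Williamson methylation of the remaining chelated phenol, which needs only excess iodide and mild heating.

Step 4
Reactants: 2 2,4,6-trihydroxy-3-methylbenzaldehyde
Product: 5 2,6-dihydroxy-4-methoxy-3-methylbenzaldehyde
Conditions: MeI (1.0 equiv), K2CO3 (1.0 equiv), acetone, 0 °C → rt
Reagents that add atoms: iodomethane, CI
Why: Williamson methylation with one equivalent of base, which should select the 4-OH as the most acidic hydroxyl and the only one not held in a hydrogen bond to the aldehyde.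

Step 5
Reactants: 5 2,6-dihydroxy-4-methoxy-3-methylbenzaldehyde
Product: 6 2,6-bis(benzyloxy)-4-methoxy-3-methylbenzaldehyde (aldehyde C)
Conditions: BnBr (2.5 equiv), K2CO3, Bu4NI (cat.), DMF, 70 °C
Reagents that add atoms: benzyl bromide, BrCc1ccccc1
Why: exhaustive Williamson benzylation; both remaining hydroxyls are ortho to the aldehyde and need excess bromide, iodide catalysis and heat.

Step 6
Reactants: 4 aldehyde A; 7 methyl acetoacetate
Product: 9 methyl 2-(ArA-methyl)-3-oxobutanoate, via arylidene acetoacetate 8 (not isolated)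
Conditions: 7 (1.5 equiv), piperidine (cat.), AcOH (cat.), diethyl 2,6-dimethyl-1,4-dihydropyridine-3,5-dicarboxylate (Hantzsch ester, 1.2 equiv), EtOH, 60 °C
Reagents that add atoms: none
Why: Knoevenagel condensation followed in the same flask by conjugate transfer hydrogenation of 8 by the Hantzsch ester (reductive alkylation), which gives mono-C-benzylation at the α-carbon without a labile 2,4,6-trialkoxybenzyl halide.

Step 7
Reactants: 9 methyl 2-(ArA-methyl)-3-oxobutanoate; 6 aldehyde C
Product: 10 methyl 5-ArC-5-hydroxy-2-(ArA-methyl)-3-oxopentanoate (diastereomer mixture)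
Conditions: LiN(CHMe2)2 (2.2 equiv), THF, −78 → 0 °C; then 6, −78 °C; aq. NH4Cl at −78 °C
Reagents that add atoms: none
Why: aldol addition of a β-keto ester dianion, which reacts at its γ-carbon (the last-formed and most basic site); aldehyde 6 cannot enolise and both stereocentres are removed later.

Step 8
Reactants: 10 methyl 5-ArC-5-hydroxy-2-(ArA-methyl)-3-oxopentanoate
Product: 11 methyl 5-ArC-2-(ArA-methyl)-3-oxopentanoate
Conditions: Et3SiH (5 equiv), CF3CO2H (5 equiv), CH2Cl2, −20 → 0 °C
Reagents that add atoms: none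
Why: ionic hydrogenation: the benzylic hydroxyl ionises under acid to a cation stabilised by three ring oxygens, and Et3SiH in excess delivers hydride faster than another arene can add.

Step 9
Reactants: 11 methyl 5-ArC-2-(ArA-methyl)-3-oxopentanoate
Product: 12 methyl 5-ArC-2-(ArA-methyl)-3-(trimethylsilyloxy)pent-2-enoate (E/Z mixture)
Conditions: Me3SiCl, Et3N, toluene, rt, 48 h; filtration under Ar
Reagents that add atoms: chlorotrimethylsilane, C[Si](C)(C)Cl
Why: O-silylation of the β-keto ester enol with silyl chloride and amine base, the usual first stage towards 1,3-bis(silyloxy)dienes.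

Step 10
Reactants: 12 methyl 5-ArC-2-(ArA-methyl)-3-(trimethylsilyloxy)pent-2-enoate
Product: 13 5-ArC-2-(ArA-methyl)-1-methoxy-1,3-bis(trimethylsilyloxy)penta-1,3-diene (isomer mixture, used crude)
Conditions: LiN(CHMe2)2 (1.2 equiv), THF, −78 °C; Me3SiCl, −78 → 0 °C; pentane, filtration under Ar
Reagents that add atoms: chlorotrimethylsilane, C[Si](C)(C)Cl
Why: kinetic γ-deprotonation of the β-silyloxy enoate gives the extended ester dienolate, which is silylated on oxygen to the 1-methoxy-1,3-bis(silyloxy)diene.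

Step 11
Reactants: 14 trichloroethylene
Product: 15 (E)-1,2-dichloro-1-(propan-2-yloxy)ethene
Conditions: propan-2-ol, KH, THF, 0 °C; then 14, −40 °C → rt
Reagents that add atoms: propan-2-ol, CC(C)O
Why: base-mediated addition–elimination of an alkoxide to trichloroethylene (through dichloroacetylene and anti addition) gives the 1,2-dichlorovinyl ether, the standard precursor of alkoxyacetylenes; isopropyl is chosen because BCl3 cleaves a secondary-alkyl aryl ether in the presence of methyl ethers.

Step 12
Reactants: 15 (E)-1,2-dichloro-1-(propan-2-yloxy)ethene; 16 N-methoxy-N-methylacetamide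
Product: 18 4-(propan-2-yloxy)but-3-yn-2-one, via lithium isopropoxyacetylide 17 (not isolated)
Conditions: n-BuLi (2.2 equiv), THF, −78 → −40 °C; then 16, −78 → −20 °C; cold pH 7 buffer; used without distillation
Reagents that add atoms: none
Why: dehydrochlorination and chlorine–lithium exchange give the lithium alkoxyacetylide, whose acylation by a Weinreb amide stops at the ketone because the chelated tetrahedral adduct survives until work-up.

Step 13
Reactants: 13 5-ArC-2-(ArA-methyl)-1-methoxy-1,3-bis(trimethylsilyloxy)penta-1,3-diene; 18 4-(propan-2-yloxy)but-3-yn-2-one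
Product: 21 1-[3-(ArC-methyl)-5-(ArA-methyl)-4,6-dihydroxy-2-(propan-2-yloxy)phenyl]ethan-1-one, via cyclohexadiene cycloadduct 19 (not isolated), via bis-silyl ether 20 (not isolated)
Conditions: 18 (1.3 equiv), Me3SiOTf (0.3 equiv), CH2Cl2, −78 → −20 °C; then 1 M HCl, THF, rt
Reagents that add atoms: none
Why: Proposed new method: O-silylation of ynone 18 by Me3SiOTf makes its isopropoxy-bearing carbon a strong electrophile that is attacked by the diene terminus C4, the former γ-carbon (Mukaiyama–Michael step, bond B2–B3), and the silyloxyallene so formed adds through its central carbon to the silylated ester carbon C1 (bond B1–B6), which amounts to a stepwise polar Diels–Alder reaction. The closest known reaction type is the cycloaromatisation of 1-alkoxy-1,3-bis(silyloxy)dienes with acetylenic ketones and esters to resorcinols; not yet shown are a 4-alkoxy ynone as the two-carbon partner and a diene substituted at both C2 and C4. Ring B closes in a six-membered formal [4+2] mode (allene carbon onto the oxocarbenium carbon of the ketene acetal), after which 1,4-elimination of methanol from 19 and hydrolysis of the two silyl ethers of 20 on acidic work-up give the arene. No new stereocentre persists, since the two sp3 ring carbons of 19 and the diene geometry are erased by aromatisation. The step needs regioselectivity and [4+2] instead of [3+3] closure: the first rests on polar matching of the most nucleophilic diene carbon (C4) with the β-carbon of the ynone, which places acetyl between two oxygen-bearing carbons, and the second on the arylmethyl group at C2, which leaves the aldol-type closure no hydrogen for aromatisation so that only closure on C1 leads to an arene.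

Step 14
Reactants: 21 1-[3-(ArC-methyl)-5-(ArA-methyl)-4,6-dihydroxy-2-(propan-2-yloxy)phenyl]ethan-1-one; 22 butanoyl chloride
Product: 23 1-[3-{[2,6-bis(benzyloxy)-5-butanoyl-4-methoxy-3-methylphenyl]methyl}-5-{[4,6-bis(benzyloxy)-5-butanoyl-2-methoxy-3-methylphenyl]methyl}-4,6-dihydroxy-2-(propan-2-yloxy)phenyl]ethan-1-one
Conditions: 22 (3 equiv), TiCl4 (4 equiv), CH2Cl2, −78 → −30 °C; cold aq. NaHCO3
Reagents that add atoms: none
Why: Friedel–Crafts acylation; each outer ring has exactly one unsubstituted carbon, flanked by two alkoxy groups and strongly activated, whereas ring B is fully substituted and deactivated by its acetyl group.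

Step 15
Reactants: 23 the bis-butyryl compound of step 14
Product: 24 target, 1-[3-{[5-butanoyl-2,6-dihydroxy-4-methoxy-3-methylphenyl]methyl}-5-{[5-butanoyl-4,6-dihydroxy-2-methoxy-3-methylphenyl]methyl}-2,4,6-trihydroxyphenyl]ethan-1-one
Conditions: BCl3 (12 equiv), C6HMe5 (12 equiv), CH2Cl2, −78 → 0 °C; MeOH, then H2O
Reagents that add atoms: none
Why: Lewis acid ether cleavage with a cation scavenger: BCl3 ionises benzyl and isopropyl aryl ethers at low temperature while aryl methyl ethers persist (the methoxy group next to the ring-C butyryl is shielded once the benzyl ether on the other side of that carbonyl has formed the boron chelate), and pentamethylbenzene traps the benzyl cations.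

**Compound list**
1 | 2-methylphloroglucinol | Cc1c(O)cc(O)cc1O | starting material
2 | 2,4,6-trihydroxy-3-methylbenzaldehyde | O=Cc1c(O)c(C)c(O)cc1O | intermediate
3 | 4,6-bis(benzyloxy)-2-hydroxy-3-methylbenzaldehyde | O=Cc1c(O)c(C)c(OCc2ccccc2)cc1OCc1ccccc1 | intermediate
4 | 4,6-bis(benzyloxy)-2-methoxy-3-methylbenzaldehyde (aldehyde A) | O=Cc1c(OC)c(C)c(OCc2ccccc2)cc1OCc1ccccc1 | intermediate
5 | 2,6-dihydroxy-4-methoxy-3-methylbenzaldehyde | O=Cc1c(O)c(C)c(OC)cc1O | intermediate
6 | 2,6-bis(benzyloxy)-4-methoxy-3-methylbenzaldehyde (aldehyde C) | O=Cc1c(OCc2ccccc2)c(C)c(OC)cc1OCc1ccccc1 | intermediate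
7 | methyl acetoacetate | CC(=O)CC(=O)OC | starting material
8 | methyl 2-(ArA-methylidene)-3-oxobutanoate (E/Z mixture, not isolated) | CC(=O)C(=Cc1c(OC)c(C)c(OCc2ccccc2)cc1OCc1ccccc1)C(=O)OC | intermediate
9 | methyl 2-(ArA-methyl)-3-oxobutanoate (racemic) | CC(=O)C(Cc1c(OC)c(C)c(OCc2ccccc2)cc1OCc1ccccc1)C(=O)OC | intermediate
10 | methyl 5-ArC-5-hydroxy-2-(ArA-methyl)-3-oxopentanoate (diastereomer mixture) | COC(=O)C(Cc1c(OC)c(C)c(OCc2ccccc2)cc1OCc1ccccc1)C(=O)CC(O)c1c(OCc2ccccc2)c(C)c(OC)cc1OCc1ccccc1 | intermediate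
11 | methyl 5-ArC-2-(ArA-methyl)-3-oxopentanoate (racemic) | COC(=O)C(Cc1c(OC)c(C)c(OCc2ccccc2)cc1OCc1ccccc1)C(=O)CCc1c(OCc2ccccc2)c(C)c(OC)cc1OCc1ccccc1 | intermediate
12 | methyl 5-ArC-2-(ArA-methyl)-3-(trimethylsilyloxy)pent-2-enoate (E/Z mixture) | COC(=O)C(Cc1c(OC)c(C)c(OCc2ccccc2)cc1OCc1ccccc1)=C(O[Si](C)(C)C)CCc1c(OCc2ccccc2)c(C)c(OC)cc1OCc1ccccc1 | intermediate
13 | 5-ArC-2-(ArA-methyl)-1-methoxy-1,3-bis(trimethylsilyloxy)penta-1,3-diene (isomer mixture) | COC(O[Si](C)(C)C)=C(Cc1c(OC)c(C)c(OCc2ccccc2)cc1OCc1ccccc1)C(O[Si](C)(C)C)=CCc1c(OCc2ccccc2)c(C)c(OC)cc1OCc1ccccc1 | intermediate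
14 | trichloroethylene | ClC=C(Cl)Cl | starting material
15 | (E)-1,2-dichloro-1-(propan-2-yloxy)ethene | CC(C)O/C(Cl)=C\Cl | intermediate
16 | N-methoxy-N-methylacetamide | CC(=O)N(C)OC | starting material
17 | lithium 2-(propan-2-yloxy)ethynide (not isolated) | [Li]C#COC(C)C | intermediate
18 | 4-(propan-2-yloxy)but-3-yn-2-one | CC(=O)C#COC(C)C | intermediate
19 | 1-[6-methoxy-2-(propan-2-yloxy)-4,6-bis(trimethylsilyloxy)-3-(ArC-methyl)-5-(ArA-methyl)cyclohexa-1,4-dien-1-yl]ethan-1-one (diastereomer mixture, not isolated) | CC(=O)C1=C(OC(C)C)C(Cc2c(OCc3ccccc3)c(C)c(OC)cc2OCc2ccccc2)C(O[Si](C)(C)C)=C(Cc2c(OC)c(C)c(OCc3ccccc3)cc2OCc2ccccc2)C1(OC)O[Si](C)(C)C | intermediate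
20 | 1-[3-(ArC-methyl)-5-(ArA-methyl)-2-(propan-2-yloxy)-4,6-bis(trimethylsilyloxy)phenyl]ethan-1-one (not isolated) | CC(=O)c1c(OC(C)C)c(Cc2c(OCc3ccccc3)c(C)c(OC)cc2OCc2ccccc2)c(O[Si](C)(C)C)c(Cc2c(OC)c(C)c(OCc3ccccc3)cc2OCc2ccccc2)c1O[Si](C)(C)C | intermediate
21 | 1-[3-(ArC-methyl)-5-(ArA-methyl)-4,6-dihydroxy-2-(propan-2-yloxy)phenyl]ethan-1-one | CC(=O)c1c(OC(C)C)c(Cc2c(OCc3ccccc3)c(C)c(OC)cc2OCc2ccccc2)c(O)c(Cc2c(OC)c(C)c(OCc3ccccc3)cc2OCc2ccccc2)c1O | intermediate
22 | butanoyl chloride | CCCC(Cl)=O | starting material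
23 | 1-[3-{[2,6-bis(benzyloxy)-5-butanoyl-4-methoxy-3-methylphenyl]methyl}-5-{[4,6-bis(benzyloxy)-5-butanoyl-2-methoxy-3-methylphenyl]methyl}-4,6-dihydroxy-2-(propan-2-yloxy)phenyl]ethan-1-one | CC(=O)c1c(OC(C)C)c(Cc2c(OCc3ccccc3)c(C)c(OC)c(C(=O)CCC)c2OCc2ccccc2)c(O)c(Cc2c(OC)c(C)c(OCc3ccccc3)c(C(=O)CCC)c2OCc2ccccc2)c1O | intermediate
24 | CNP0184345.0, 1-[3-{[5-butanoyl-2,6-dihydroxy-4-methoxy-3-methylphenyl]methyl}-5-{[5-butanoyl-4,6-dihydroxy-2-methoxy-3-methylphenyl]methyl}-2,4,6-trihydroxyphenyl]ethan-1-one | CCCC(=O)c1c(O)c(C)c(OC)c(Cc2c(O)c(Cc3c(O)c(C)c(OC)c(C(=O)CCC)c3O)c(O)c(C(C)=O)c2O)c1O | target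

**Totals**
Total steps: 15. Longest linear sequence: 11 steps (steps 1, 2, 3, 6, 7, 8, 9, 10, 13, 14, 15).

**Steps most likely to fail**

Step 13 (new method). The donor-substituted ynone may be too weak an electrophile. The reaction may also stop at the open-chain Michael adduct without closure onto the ester carbon. The diene may be protodesilylated, or the ynol ether may fragment with loss of propene, before the union takes place. The fallback uses known chemistry and forms the same two ring-B bonds in separate operations. It sets out from 11: its dianion (LiN(CHMe2)2, 3 equiv, THF, −78 °C) would be acylated at the γ-carbon by N-methoxy-N-methyl-2-(2-methyl-1,3-dioxolan-2-yl)acetamide to give the dioxolane-protected diketo ester F1. Aqueous acid would remove the ketal to give the 3,5,7-triketo ester F2. Mg(OMe)2 in MeOH would then effect the Claisen-type cyclisation (the acetyl-flanked CH2 onto the ester carbon) to the ring-B triol F3; the aldol alternative is again blocked by the substituent at C2. F3 would be butyrylated as in step 14 to the bis-butyryl tetrabenzyl ether F4, and hydrogenolysis (H2, Pd/C, EtOAc) of the four benzyl ethers would return to the route at 24.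

Step 14. The electron-rich outer rings may suffer ipso attack by protons or acylium ions, which would break the diarylmethane bridges. TiCl4 may cleave ethers prematurely, and the ring-B phenols may be O-acylated in competition with C-acylation. The fallback avoids a strong Lewis acid and builds each butyryl group in two bond-forming stages. It sets out from 21: Vilsmeier–Haack formylation (POCl3, DMF) of the two free ring carbons would give the dialdehyde F5. Excess n-PrMgBr (THF, −78 °C) would add to both aldehydes to give the bis(1-hydroxybutyl) compound F6, the hindered ring-B acetyl being shielded as its chelated magnesium phenoxide or enolate. MnO2 (CH2Cl2, rt) would oxidise the two electron-rich benzylic alcohols and return to the route at 23.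

Step 15. Prolonged exposure to excess BCl3 may cleave the methyl ether next to the ring-C butyryl group by chelation, released benzyl cations may C-alkylate the polyphenol, and the acid may cut a methylene bridge. The fallback separates the two kinds of ether cleavage. It sets out from 23: hydrogenolysis (H2, Pd/C, EtOAc, rt) would remove the four benzyl ethers under neutral conditions to give the ring-B isopropyl ether F7. A short treatment with BCl3 (2–3 equiv, CH2Cl2, −78 → −20 °C) would then remove only the isopropyl group and return to the route at 24.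

**Further compounds**
F1 | step 13 | methyl 2-(ArA-methyl)-4-(ArC-methyl)-6-(2-methyl-1,3-dioxolan-2-yl)-3,5-dioxohexanoate | COC(=O)C(Cc1c(OC)c(C)c(OCc2ccccc2)cc1OCc1ccccc1)C(=O)C(Cc1c(OCc2ccccc2)c(C)c(OC)cc1OCc1ccccc1)C(=O)CC1(C)OCCO1
F2 | step 13 | methyl 2-(ArA-methyl)-4-(ArC-methyl)-3,5,7-trioxooctanoate | COC(=O)C(Cc1c(OC)c(C)c(OCc2ccccc2)cc1OCc1ccccc1)C(=O)C(Cc1c(OCc2ccccc2)c(C)c(OC)cc1OCc1ccccc1)C(=O)CC(C)=O
F3 | step 13 | 1-[3-(ArC-methyl)-5-(ArA-methyl)-2,4,6-trihydroxyphenyl]ethan-1-one | CC(=O)c1c(O)c(Cc2c(OCc3ccccc3)c(C)c(OC)cc2OCc2ccccc2)c(O)c(Cc2c(OC)c(C)c(OCc3ccccc3)cc2OCc2ccccc2)c1O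
F4 | step 13 | 1-[3-{[2,6-bis(benzyloxy)-5-butanoyl-4-methoxy-3-methylphenyl]methyl}-5-{[4,6-bis(benzyloxy)-5-butanoyl-2-methoxy-3-methylphenyl]methyl}-2,4,6-trihydroxyphenyl]ethan-1-one | CC(=O)c1c(O)c(Cc2c(OCc3ccccc3)c(C)c(OC)c(C(=O)CCC)c2OCc2ccccc2)c(O)c(Cc2c(OC)c(C)c(OCc3ccccc3)c(C(=O)CCC)c2OCc2ccccc2)c1O
F5 | step 14 | 3-{[3-acetyl-5-{[4,6-bis(benzyloxy)-5-formyl-2-methoxy-3-methylphenyl]methyl}-4,6-dihydroxy-2-(propan-2-yloxy)phenyl]methyl}-2,4-bis(benzyloxy)-6-methoxy-5-methylbenzaldehyde (dialdehyde of 21) | CC(=O)c1c(OC(C)C)c(Cc2c(OCc3ccccc3)c(C)c(OC)c(C=O)c2OCc2ccccc2)c(O)c(Cc2c(OC)c(C)c(OCc3ccccc3)c(C=O)c2OCc2ccccc2)c1O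
F6 | step 14 | bis(1-hydroxybutyl) analogue of 23 (butanoyl groups replaced by CH(OH)CH2CH2CH3, diastereomer mixture) | CC(=O)c1c(OC(C)C)c(Cc2c(OCc3ccccc3)c(C)c(OC)c(C(O)CCC)c2OCc2ccccc2)c(O)c(Cc2c(OC)c(C)c(OCc3ccccc3)c(C(O)CCC)c2OCc2ccccc2)c1O
F7 | step 15 | 1-[3-{[5-butanoyl-2,6-dihydroxy-4-methoxy-3-methylphenyl]methyl}-5-{[5-butanoyl-4,6-dihydroxy-2-methoxy-3-methylphenyl]methyl}-4,6-dihydroxy-2-(propan-2-yloxy)phenyl]ethan-1-one | CC(=O)c1c(OC(C)C)c(Cc2c(O)c(C)c(OC)c(C(=O)CCC)c2O)c(O)c(Cc2c(OC)c(C)c(O)c(C(=O)CCC)c2O)c1O
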